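C1 quaternary (CH3, acyl), C2 sec-butyl, C3=C4, C4a/C8a fusion, C5 ester O, C6 OH, C8 CH3; ring A = C1-C2-C3-C4-C4a-C8a, ring B = C4a-C5-C6-C7-C8-C8a; β = face of the C8 methyl.
Cuts, in retrosynthetic order: the C5–O acyl bond; the side-chain C–C bond next to the ketone and the C1–CH3 bond (back to a C1 carboxyl); C3=C4 back to a C4 enol ether; then ring A at C2–C3 and C1–C8a.
Enabling feature: C4 sits between C3 and the fusion carbon C4a, so with oxygen on C4 the unit C3=C4(OSi)–C4a=C8a is a 2-silyloxydiene built on intact ring B, and C1–C2 (acyl on C1, sec-butyl on C2, trans) is an (E)-enoyl dienophile.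
Forward: ring B is made from (R)-pulegone and given the silyloxyvinyl arm; the dienophile comes from (R)-2-methylbutanoic acid; ring A closes by Diels–Alder reaction; then C4 ketone to C3=C4, C1 methylation, carboxyl to hydroxyethyl ketone, diol release, C5 acylation.
Stereochemistry: C8 and the sec-butyl carbon from the chiral pool; C5/C6 by osmylation anti to an allylic OH set cis to the methyl; C1, C2, C8a in the cycloaddition (diene face anti to C8-CH3, endo, matched chiral imide); C4a by equilibration to the trans-decalone; quaternary C1 by enolate methylation anti to the sec-butyl group.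
Key step: step 14

Remark: alcohols are taken to open 3-methylglutaconic anhydride at the carbonyl attached to its CH2 group (the non-conjugated one), so that the conjugated carboxyl is released as the free acid with the ring-enforced Z geometry.

Step 1
Reactants: 1 (R)-(+)-pulegone
Product: 2 pulegone oxide (both epoxide epimers)
Conditions: 30% H2O2, LiOH (cat.), MeOH, 0 °C to rt
Reagents that add atoms: hydrogen peroxide, OO
Why: Weitz–Scheffer nucleophilic epoxidation of the enone; the epoxide configuration is irrelevant because this carbon becomes sp2 again, and the methyl-bearing stereocentre is not touched.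

Step 2
Reactants: 2 pulegone oxide
Product: 3 (5R)-5-methyl-2-(phenylsulfanyl)cyclohexan-1-one (C2 epimers)
Conditions: PhSH (1.1 equiv), NaH (0.1 equiv), THF, reflux
Reagents that add atoms: thiophenol, Sc1ccccc1
Why: thiolate opens the α,β-epoxy ketone at the α-carbon and the resulting β-alkoxide fragments by retro-aldol loss of acetone, the enolate being reprotonated by thiophenol so that base is needed only in catalytic amount.

Step 3
Reactants: 3 (5R)-5-methyl-2-(phenylsulfanyl)cyclohexan-1-one
Product: 5 (R)-5-methylcyclohex-2-en-1-one, via sulfoxide 4 (not isolated)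
Conditions: m-CPBA (1.0 equiv), CH2Cl2, −78 °C; then CaCO3, toluene, 90 °C
Reagents that add atoms: none
Why: sulfide oxidation followed by thermal syn-elimination of the α-sulfinyl ketone, which can only place the double bond between C2 and C3 and leaves the C5 stereocentre intact.

Step 4
Reactants: 5 (R)-5-methylcyclohex-2-en-1-one
Product: 6 (1R,5R)-5-methylcyclohex-2-en-1-ol (OH cis to CH3)
Conditions: NaBH4, CeCl3·7H2O, MeOH, −78 to 0 °C
Reagents that add atoms: none
Why: Luche 1,2-reduction in which hydride adds axially to the conformer with an equatorial methyl group, which should give mainly the cis (diequatorial) allylic alcohol.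

Step 5
Reactants: 6 (1R,5R)-5-methylcyclohex-2-en-1-ol
Product: 8 ring-B acetonide alcohol, via triol 7 (not isolated)
Conditions: OsO4 (2 mol%), NMO (1.3 equiv), acetone/H2O, rt; concentrate; then 2,2-dimethoxypropane, p-TsOH (cat.), acetone, rt
Reagents that add atoms: osmium tetroxide (catalytic oxygen carrier), O=[Os](=O)(=O)=O; N-methylmorpholine N-oxide, C[N+]1([O-])CCOCC1; water, O; 2,2-dimethoxypropane, COC(C)(C)OC
Why: Upjohn dihydroxylation, in which the osmium reagent approaches a cyclohexenol on the face anti to the allylic hydroxyl and therefore anti to the methyl group, sets the cis-diol, and the isopropylidene acetal then forms on the cis pair and leaves the trans hydroxyl free.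

Step 6
Reactants: 8 ring-B acetonide alcohol
Product: 9 ring-B ketone
Conditions: Dess–Martin periodinane, CH2Cl2, 0 °C to rt
Reagents that add atoms: none
Why: Dess–Martin oxidation of the secondary alcohol under near-neutral conditions that neither cleave the acetonide nor disturb the α-alkoxy centre, whose cis dioxolane fusion is the stable one in any case.

Step 7
Reactants: 9 ring-B ketone
Product: 10 ring-B enol triflate
Conditions: KHMDS, THF, −78 °C; then PhNTf2, −78 to 0 °C
Reagents that add atoms: N-phenylbis(trifluoromethanesulfonimide), O=S(=O)(N(c1ccccc1)S(=O)(=O)C(F)(F)F)C(F)(F)F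
Why: kinetic deprotonation by the hindered amide base at the CH2 group, away from the oxygen-bearing methine, followed by O-sulfonylation of the enolate.

Step 8
Reactants: 10 ring-B enol triflate
Product: 12 ring-B acetyl enone, via ethoxydiene 11 (not isolated)
Conditions: tributyl(1-ethoxyvinyl)stannane, Pd(PPh3)4 (5 mol%), LiCl, THF, 65 °C; then 1 M HCl, THF, 0 °C, short
Reagents that add atoms: tributyl(1-ethoxyvinyl)stannane, CCCC[Sn](CCCC)(CCCC)C(=C)OCC; water, O
Why: Stille coupling of the alkenyl triflate with an acetyl-anion equivalent and mild hydrolysis of the enol ether, which is much faster than cleavage of the acetonide.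

Step 9
Reactants: 12 ring-B acetyl enone
Product: 13 ring-B 2-silyloxydiene
Conditions: TBSOTf, Et3N, CH2Cl2, −78 to 0 °C
Reagents that add atoms: tert-butyldimethylsilyl trifluoromethanesulfonate, CC(C)(C)[Si](C)(C)OS(=O)(=O)C(F)(F)F
Why: soft enolisation of the methyl ketone (O-silylation, then loss of a methyl proton) gives the cross-conjugated silyl dienol ether and leaves the γ-stereocentre C8 untouched.

Step 10
Reactants: 14 (R)-2-methylbutanoic acid
Product: 15 (R)-2-methylbutan-1-ol
Conditions: LiAlH4, Et2O, 0 °C to reflux
Reagents that add atoms: none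
Why: hydride reduction of the carboxylic acid, in which the carboxylate is not enolised and the α-stereocentre is kept.

Step 11
Reactants: 15 (R)-2-methylbutan-1-ol; 16 methyl (triphenylphosphoranylidene)acetate
Product: 18 methyl (R,E)-4-methylhex-2-enoate, via aldehyde 17 (not isolated)
Conditions: TEMPO (10 mol%), PhI(OAc)2 (1.1 equiv), CH2Cl2, rt; then 16, rt
Reagents that add atoms: none
Why: nitroxyl-catalysed oxidation and Wittig olefination with the stabilised ylide in one flask, which gives the E-enoate and avoids isolating the volatile, epimerisable α-branched aldehyde.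

Step 12
Reactants: 18 methyl (R,E)-4-methylhex-2-enoate
Product: 19 (R,E)-4-methylhex-2-enoic acid
Conditions: LiOH, THF/H2O, rt; then 1 M HCl
Reagents that add atoms: lithium hydroxide, [Li+].[OH-]
Why: ester saponification under conditions too mild to deprotonate the γ-position.

Step 13
Reactants: 19 (R,E)-4-methylhex-2-enoic acid; 20 (S)-4-benzyloxazolidin-2-one
Product: 22 (S)-4-benzyl-3-[(R,E)-4-methylhex-2-enoyl]oxazolidin-2-one, via mixed anhydride 21 (not isolated)
Conditions: PivCl, Et3N, THF, −20 °C; then LiCl, 20, −20 °C to rt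
Reagents that add atoms: none
Why: N-acylation of the oxazolidinone through the mixed pivalic anhydride, which is attacked at the less hindered enoyl carbonyl; the chelating imide is chosen because it is a far stronger dienophile than the methyl ester and carries a face-directing group.

Step 14
Reactants: 13 ring-B 2-silyloxydiene; 22 (S)-4-benzyl-3-[(R,E)-4-methylhex-2-enoyl]oxazolidin-2-one
Product: 23 cycloadduct (C4 silyl enol ether)
Conditions: Me2AlCl (1.5 equiv), CH2Cl2, −78 °C, 22 precomplexed; then 13 (1.3 equiv), −78 to −30 °C; aq. NaHCO3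
Reagents that add atoms: none
Why: Me2AlCl binds both imide carbonyls and turns 22 into a cationic s-cis N-enoyl complex, which adds to the electron-rich diene either in one asynchronous [4+2] event or by Mukaiyama–Michael attack of C3 on the β-carbon followed by closure of the aluminium enolate carbon on C8a of the silyloxyallyl cation; both paths end at the same C4 silyl enol ether. The closest known reactions are Lewis-acid-promoted Diels–Alder additions of chelated N-enoyl oxazolidinones to acyclic dienes and of 1-(1-silyloxyvinyl)cyclohexenes to β-substituted acrylic acid derivatives. Ring A is closed as a six-membered carbocycle in cycloaddition mode, the C2–C3 and C1–C8a bonds forming suprafacially on both partners. C8a is set by approach to the diene face anti to the pseudoaxial C8 methyl group, C1 and C2 by the dienophile face left open by the benzyl group of the auxiliary together with the E geometry (acyl and sec-butyl trans), and the endo position of the acyl group ties the partners together so that the sec-butyl group ends up trans to the C8a–C8 bond. The step needs regioselectivity, endo selectivity and diene-face selectivity: the first follows from the 4-silyloxy group and the ring alkyl group, which both make C3 the nucleophilic terminus, the second from the chelated acyl group, and the third is reinforced because the (S)-benzyl auxiliary exposes the Cα-si face, which in the endo mode pairs only with the diene face anti to the C8 methyl (matched case).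

Step 15
Reactants: 23 cycloadduct (C4 silyl enol ether)
Product: 24 trans-decalone imide
Conditions: TBAF, AcOH (1:1), THF, 0 °C; then DBU (0.2 equiv), rt
Reagents that add atoms: none
Why: fluoride cleaves the silyl enol ether and the C4a proton is placed under thermodynamic control, where the trans-fused decalone (4aα-H) should prevail because the cis isomer must put C4 syn-axial to the C6 oxygen or the C1 and C5 substituents syn-diaxial, while the C5–O bond lies near the enolate plane so that β-elimination is stereoelectronically disfavoured.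

Step 16
Reactants: 24 trans-decalone imide
Product: 25 Δ3 enol triflate
Conditions: KHMDS (1.05 equiv), THF, −78 °C; then PhNTf2, −78 to −20 °C
Reagents that add atoms: N-phenylbis(trifluoromethanesulfonimide), O=S(=O)(N(c1ccccc1)S(=O)(=O)C(F)(F)F)C(F)(F)F
Why: kinetic deprotonation takes the C3 methylene in preference to the C4a methine and to the strained imide α-CH, and O-triflation of that enolate fixes the double bond between C3 and C4.

Step 17
Reactants: 25 Δ3 enol triflate
Product: 26 Δ3-octalin imide
Conditions: Pd(OAc)2 (5 mol%), PPh3 (10 mol%), HCO2H, n-Bu3N, DMF, 60 °C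
Reagents that add atoms: none
Why: palladium-catalysed formate reduction of the alkenyl triflate (oxidative addition, formate exchange, decarboxylation, reductive elimination) replaces OTf by H without touching any stereocentre.

Step 18
Reactants: 26 Δ3-octalin imide
Product: 27 benzyl ester
Conditions: BnOH (2 equiv), n-BuLi (1.5 equiv), THF, 0 °C; then 26, 0 °C
Reagents that add atoms: benzyl alcohol (as lithium benzyloxide), OCc1ccccc1
Why: lithium benzyloxide attacks the exocyclic imide carbonyl and releases the oxazolidinone, a transesterification known for α-branched cycloadducts, and any epimerisation at C1 is harmless because C1 is alkylated next.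

Step 19
Reactants: 27 benzyl ester
Product: 28 C1-methylated benzyl ester
Conditions: LDA (1.5 equiv), THF/DMPU, −78 to −20 °C; then MeI, −78 to 0 °C
Reagents that add atoms: iodomethane, CI
Why: alkylation of the ester enolate, in which C1 becomes trigonal so that either C1 epimer converges and methyl iodide enters on the α face, anti to the pseudoaxial sec-butyl group on C2, leaving CH3 α and the carboxyl β.

Step 20
Reactants: 28 C1-methylated benzyl ester
Product: 29 neopentyl alcohol
Conditions: LiAlH4, THF, 0 °C to reflux
Reagents that add atoms: none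
Why: hydride reduction of the hindered ester, to which the acetonide and the isolated ring alkene are inert.

Step 21
Reactants: 29 neopentyl alcohol
Product: 30 quaternary aldehyde
Conditions: Dess–Martin periodinane, CH2Cl2, rt
Reagents that add atoms: none
Why: Dess–Martin oxidation of the primary alcohol to an aldehyde that has no α-hydrogen and therefore cannot epimerise or enolise.

Step 22
Reactants: 30 quaternary aldehyde
Product: 31 vinyl carbinol (both carbinol epimers)
Conditions: CH2=CHMgBr (3 equiv), THF, −78 to 0 °C
Reagents that add atoms: vinylmagnesium bromide, C=C[Mg]Br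
Why: Grignard addition to the non-enolisable aldehyde, the configuration of the new carbinol being irrelevant because it is oxidised in the next step.

Step 23
Reactants: 31 vinyl carbinol
Product: 32 vinyl ketone
Conditions: Dess–Martin periodinane, CH2Cl2, 0 °C to rt
Reagents that add atoms: none
Why: Dess–Martin oxidation of the allylic alcohol to the enone, which is carried on without storage.

Step 24
Reactants: 32 vinyl ketone
Product: 33 PMB-protected hydroxyethyl ketone
Conditions: 4-methoxybenzyl alcohol (3 equiv), PMe3 (10 mol%), THF, rt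
Reagents that add atoms: 4-methoxybenzyl alcohol, COc1ccc(CO)cc1
Why: phosphine-catalysed oxa-Michael addition, in which the phosphonium enolate formed from the enone deprotonates the alcohol and the alkoxide adds to the unsubstituted β-carbon, installs the terminal oxygen already protected.

Step 25
Reactants: 33 PMB-protected hydroxyethyl ketone
Product: 34 5,6-diol
Conditions: AcOH/H2O (4:1), 50 °C
Reagents that add atoms: none
Why: acid hydrolysis of the isopropylidene acetal under conditions that the PMB ether, the ring alkene and the β-alkoxy ketone should tolerate.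

Step 26
Reactants: 34 5,6-diol; 35 3-methylglutaconic anhydride
Product: 36 O-PMB tandyukisin C
Conditions: 35 (1.2 equiv), DMAP (0.1 equiv), CH2Cl2, 0 °C to rt
Reagents that add atoms: none
Why: alcoholysis of the cyclic anhydride at its non-conjugated carbonyl gives the half-ester with the Z double bond inherited from the ring, and the equatorial C5 hydroxyl should react in preference to the axial C6 hydroxyl, which is flanked by two syn-axial hydrogens (H4a, H8) and is also the less favoured acyl position thermodynamically.

Step 27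
Reactants: 36 O-PMB tandyukisin C
Product: 37 tandyukisin C
Conditions: DDQ (1.5 equiv), CH2Cl2/pH 7 buffer (10:1), 0 °C to rt
Reagents that add atoms: none
Why: oxidative cleavage of the p-methoxybenzyl ether (benzylic hydride abstraction, hydrolysis of the oxocarbenium ion) under neutral conditions that should leave the Z-enoate, the free acid and the β-hydroxy ketone untouched.

Compound list
1 | (R)-(+)-pulegone | C[C@@H]1CCC(=C(C)C)C(=O)C1 | starting material
2 | pulegone oxide, (6R)-2,2,6-trimethyl-1-oxaspiro[2.5]octan-4-one (epoxide epimers) | C[C@@H]1CCC2(OC2(C)C)C(=O)C1 | intermediate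
3 | (5R)-5-methyl-2-(phenylsulfanyl)cyclohexan-1-one (C2 epimers) | C[C@@H]1CCC(Sc2ccccc2)C(=O)C1 | intermediate
4 | (5R)-5-methyl-2-(phenylsulfinyl)cyclohexan-1-one | C[C@@H]1CCC(S(=O)c2ccccc2)C(=O)C1 | intermediate (not isolated)
5 | (R)-5-methylcyclohex-2-en-1-one | C[C@@H]1CC=CC(=O)C1 | intermediate
6 | (1R,5R)-5-methylcyclohex-2-en-1-ol (OH cis to CH3) | C[C@@H]1CC=C[C@H](O)C1 | intermediate
7 | 5-methylcyclohexane-1,2,3-triol; 1-OH cis to CH3; 2-OH and 3-OH cis to each other and trans to CH3 | C[C@@H]1C[C@@H](O)[C@@H](O)[C@H](O)C1 | intermediate (not isolated)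
8 | ring-B acetonide alcohol: 2,2,6-trimethylhexahydro-1,3-benzodioxol-4-ol; cis-fused dioxolane trans to the 6-methyl; 4-OH cis to the 6-methyl | C[C@@H]1C[C@H]2OC(C)(C)O[C@H]2[C@H](O)C1 | intermediate
9 | ring-B ketone: (3aR,6R,7aR)-2,2,6-trimethylhexahydro-1,3-benzodioxol-4-one | C[C@@H]1C[C@H]2OC(C)(C)O[C@H]2C(=O)C1 | intermediate
10 | ring-B enol triflate: 2,2,6-trimethyl-3a,6,7,7a-tetrahydro-1,3-benzodioxol-4-yl trifluoromethanesulfonate (configuration as in 9) | C[C@@H]1C[C@H]2OC(C)(C)O[C@H]2C(OS(=O)(=O)C(F)(F)F)=C1 | intermediate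
11 | 4-(1-ethoxyvinyl)-2,2,6-trimethyl-3a,6,7,7a-tetrahydro-1,3-benzodioxole (configuration as in 9) | C=C(OCC)C1=C[C@H](C)C[C@H]2OC(C)(C)O[C@H]21 | intermediate (not isolated)
12 | ring-B acetyl enone: 1-(2,2,6-trimethyl-3a,6,7,7a-tetrahydro-1,3-benzodioxol-4-yl)ethan-1-one (configuration as in 9) | CC(=O)C1=C[C@H](C)C[C@H]2OC(C)(C)O[C@H]21 | intermediate
13 | ring-B 2-silyloxydiene: tert-butyldimethyl{[1-(2,2,6-trimethyl-3a,6,7,7a-tetrahydro-1,3-benzodioxol-4-yl)vinyl]oxy}silane (configuration as in 9) | C=C(O[Si](C)(C)C(C)(C)C)C1=C[C@H](C)C[C@H]2OC(C)(C)O[C@H]21 | intermediate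
14 | (R)-2-methylbutanoic acid | CC[C@@H](C)C(=O)O | starting material
15 | (R)-2-methylbutan-1-ol | CC[C@@H](C)CO | intermediate
16 | methyl (triphenylphosphoranylidene)acetate | COC(=O)C=P(c1ccccc1)(c1ccccc1)c1ccccc1 | starting material
17 | (R)-2-methylbutanal | CC[C@@H](C)C=O | intermediate (not isolated)
18 | methyl (R,E)-4-methylhex-2-enoate | CC[C@@H](C)/C=C/C(=O)OC | intermediate
19 | (R,E)-4-methylhex-2-enoic acid | CC[C@@H](C)/C=C/C(=O)O | intermediate
20 | (S)-4-benzyloxazolidin-2-one | O=C1N[C@@H](Cc2ccccc2)CO1 | starting material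
21 | (R,E)-4-methylhex-2-enoic pivalic anhydride | CC[C@@H](C)/C=C/C(=O)OC(=O)C(C)(C)C | intermediate (not isolated)
22 | (S)-4-benzyl-3-[(R,E)-4-methylhex-2-enoyl]oxazolidin-2-one | CC[C@@H](C)/C=C/C(=O)N1[C@@H](Cc2ccccc2)COC1=O | intermediate
23 | cycloadduct: Δ4(4a)-octalin; 4-OTBS enol ether; 1α-[(S)-4-benzyl-2-oxooxazolidin-3-yl]carbonyl; 2β-[(R)-butan-2-yl]; 5α,6α-isopropylidenedioxy; 8β-methyl; 8aβ-H | CC[C@@H](C)[C@H]1CC(O[Si](C)(C)C(C)(C)C)=C2[C@@H]3OC(C)(C)O[C@@H]3C[C@@H](C)[C@@H]2[C@@H]1C(=O)N1[C@@H](Cc2ccccc2)COC1=O | intermediate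
24 | trans-decalone imide: 4-oxo; 4aα-H; 8aβ-H; other substituents as in 23 | CC[C@@H](C)[C@H]1CC(=O)[C@H]2[C@@H]3OC(C)(C)O[C@@H]3C[C@@H](C)[C@@H]2[C@@H]1C(=O)N1[C@@H](Cc2ccccc2)COC1=O | intermediate
25 | Δ3 enol triflate: 4-trifluoromethanesulfonyloxy-Δ3; other features as in 24 | CC[C@@H](C)[C@H]1C=C(OS(=O)(=O)C(F)(F)F)[C@H]2[C@@H]3OC(C)(C)O[C@@H]3C[C@@H](C)[C@@H]2[C@@H]1C(=O)N1[C@@H](Cc2ccccc2)COC1=O | intermediate
26 | Δ3-octalin imide: trans-fused (4aα-H, 8aβ-H); 1α-imide carbonyl; 2β-sec-butyl; 5α,6α-acetonide; 8β-methyl | CC[C@@H](C)[C@H]1C=C[C@H]2[C@@H]3OC(C)(C)O[C@@H]3C[C@@H](C)[C@@H]2[C@@H]1C(=O)N1[C@@H](Cc2ccccc2)COC1=O | intermediate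
27 | benzyl ester: as 26 with 1α-CO2Bn | CC[C@@H](C)[C@H]1C=C[C@H]2[C@@H]3OC(C)(C)O[C@@H]3C[C@@H](C)[C@@H]2[C@@H]1C(=O)OCc1ccccc1 | intermediate
28 | C1-methylated benzyl ester: 1α-CH3; 1β-CO2Bn | CC[C@@H](C)[C@H]1C=C[C@H]2[C@@H]3OC(C)(C)O[C@@H]3C[C@@H](C)[C@@H]2[C@@]1(C)C(=O)OCc1ccccc1 | intermediate
29 | neopentyl alcohol: 1α-CH3; 1β-CH2OH | CC[C@@H](C)[C@H]1C=C[C@H]2[C@@H]3OC(C)(C)O[C@@H]3C[C@@H](C)[C@@H]2[C@@]1(C)CO | intermediate
30 | quaternary aldehyde: 1α-CH3; 1β-CHO | CC[C@@H](C)[C@H]1C=C[C@H]2[C@@H]3OC(C)(C)O[C@@H]3C[C@@H](C)[C@@H]2[C@@]1(C)C=O | intermediate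
31 | vinyl carbinol: 1β-CH(OH)CH=CH2 (carbinol epimers) | CC[C@@H](C)[C@H]1C=C[C@H]2[C@@H]3OC(C)(C)O[C@@H]3C[C@@H](C)[C@@H]2[C@@]1(C)C(O)C=C | intermediate
32 | vinyl ketone: 1β-C(=O)CH=CH2 | CC[C@@H](C)[C@H]1C=C[C@H]2[C@@H]3OC(C)(C)O[C@@H]3C[C@@H](C)[C@@H]2[C@@]1(C)C(=O)C=C | intermediate
33 | PMB-protected hydroxyethyl ketone: 1β-C(=O)CH2CH2OPMB; acetonide intact | CC[C@@H](C)[C@H]1C=C[C@H]2[C@@H]3OC(C)(C)O[C@@H]3C[C@@H](C)[C@@H]2[C@@]1(C)C(=O)CCOCc1ccc(OC)cc1 | intermediate
34 | 5,6-diol: 5α-OH (equatorial); 6α-OH (axial); side chain as in 33 | CC[C@@H](C)[C@H]1C=C[C@H]2[C@H](O)[C@H](O)C[C@@H](C)[C@@H]2[C@@]1(C)C(=O)CCOCc1ccc(OC)cc1 | intermediate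
35 | 3-methylglutaconic anhydride | CC1=CC(=O)OC(=O)C1 | starting material
36 | O-PMB tandyukisin C: 5α-O-[(Z)-4-carboxy-3-methylbut-3-enoyl]; 6α-OH; primary OH as PMB ether | CC[C@@H](C)[C@H]1C=C[C@H]2[C@H](OC(=O)C/C(C)=C\C(=O)O)[C@H](O)C[C@@H](C)[C@@H]2[C@@]1(C)C(=O)CCOCc1ccc(OC)cc1 | intermediate
37 | tandyukisin C | CC[C@@H](C)[C@H]1C=C[C@H]2[C@H](OC(=O)C/C(C)=C\C(=O)O)[C@H](O)C[C@@H](C)[C@@H]2[C@@]1(C)C(=O)CCO | target

Total step count: 27 (9 to diene 13, 4 to dienophile 22, 14 from the cycloaddition to the target).
Longest linear sequence: 23 steps (steps 1–9 and 14–27).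

Steps most likely to fail

Step 14. The cycloaddition may stall because the β-branched dienophile is slow, the diene may be attacked on the wrong face because the dioxolane sits on the face that has to be used, or the silyl enol ether may be lost to the Lewis acid. The fallback makes the same two bonds by an anionic Michael–Michael annulation without Lewis acid. It sets out from enone 12 and ester 18: the kinetic lithium dienolate of 12 (LDA, THF, −78 °C) adds through its terminal carbon to the β-carbon of 18, and the ester enolate closes on C8a in a lithium-bridged, endo-like arrangement anti to the C8 methyl. After DBU equilibration at C4a this should give the keto methyl ester F1. Kinetic triflation at C3 (KHMDS, PhNTf2) gives the enol triflate F2, palladium/formate reduction the Δ3 methyl ester F3, and LDA/MeI the quaternary methyl ester F4. LiAlH4 reduction of F4 returns to alcohol 29.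

Step 19. Enolisation of the flanked C1–H may be incomplete, or the ester enolate, strained against the C8a–C8 bond, may fail to alkylate. The fallback moves the methylation to the aldehyde oxidation level, where the enolate carbon carries only H and O−. It sets out from 27: LiAlH4 reduction gives the primary alcohol F5 and Dess–Martin oxidation the enolisable aldehyde F6. Its potassium enolate (t-BuOK, THF, 0 °C) with MeI should be C-methylated from the α face and gives aldehyde 30 directly, so the route is rejoined at 30 and steps 20 and 21 fall away.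

Step 26. Acylation may not distinguish the two secondary hydroxyls, may go twice, or the acyl group may migrate. The fallback masks the C6 hydroxyl first by the orthoester method and sets out from diol 34. Trimethyl orthoformate and PPTS give the cyclic orthoformate F7, and brief aqueous acetic acid opens it with the ester on the axial oxygen, which gives the C6 formate with free C5 hydroxyl F8. Anhydride 35, warmed in toluene without base so that the formate does not migrate, acylates the only free secondary hydroxyl and gives the C5 half-ester C6 formate F9. The formate, far more labile than the other esters, is removed with KHCO3 in methanol at 0 °C, and the route is rejoined at 36.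

Further compounds
F1 | step 14 | keto methyl ester (trans-decalone; 1α-CO2CH3; other substituents as in 24) | CC[C@@H](C)[C@H]1CC(=O)[C@H]2[C@@H]3OC(C)(C)O[C@@H]3C[C@@H](C)[C@@H]2[C@@H]1C(=O)OC
F2 | step 14 | Δ3 enol triflate methyl ester | CC[C@@H](C)[C@H]1C=C(OS(=O)(=O)C(F)(F)F)[C@H]2[C@@H]3OC(C)(C)O[C@@H]3C[C@@H](C)[C@@H]2[C@@H]1C(=O)OC
F3 | step 14 | Δ3-octalin methyl ester (1α-CO2CH3) | CC[C@@H](C)[C@H]1C=C[C@H]2[C@@H]3OC(C)(C)O[C@@H]3C[C@@H](C)[C@@H]2[C@@H]1C(=O)OC
F4 | step 14 | quaternary methyl ester (1α-CH3; 1β-CO2CH3) | CC[C@@H](C)[C@H]1C=C[C@H]2[C@@H]3OC(C)(C)O[C@@H]3C[C@@H](C)[C@@H]2[C@@]1(C)C(=O)OC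
F5 | step 19 | primary alcohol without the C1 methyl (1α-CH2OH; 1β-H) | CC[C@@H](C)[C@H]1C=C[C@H]2[C@@H]3OC(C)(C)O[C@@H]3C[C@@H](C)[C@@H]2[C@@H]1CO
F6 | step 19 | enolisable aldehyde (1α-CHO; 1β-H) | CC[C@@H](C)[C@H]1C=C[C@H]2[C@@H]3OC(C)(C)O[C@@H]3C[C@@H](C)[C@@H]2[C@@H]1C=O
F7 | step 26 | cyclic 5,6-orthoformate of 34 (orthoester carbon epimers) | CC[C@@H](C)[C@H]1C=C[C@H]2[C@@H]3OC(OC)O[C@@H]3C[C@@H](C)[C@@H]2[C@@]1(C)C(=O)CCOCc1ccc(OC)cc1
F8 | step 26 | C6 formate with free C5 hydroxyl | CC[C@@H](C)[C@H]1C=C[C@H]2[C@H](O)[C@H](OC=O)C[C@@H](C)[C@@H]2[C@@]1(C)C(=O)CCOCc1ccc(OC)cc1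
F9 | step 26 | C5 half-ester C6 formate | CC[C@@H](C)[C@H]1C=C[C@H]2[C@H](OC(=O)C/C(C)=C\C(=O)O)[C@H](OC=O)C[C@@H](C)[C@@H]2[C@@]1(C)C(=O)CCOCc1ccc(OC)cc1
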